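**Plan**

- **Cuts (eudesmane numbering).** First C5–OOH together with the C4=C15 shift (Schenck ene). Then C4–C15 (Negishi). Then the C3–O(angelate) bond together with C4 itself, which is taken out of ring A as a carbene carbon. This leaves an A-nor hydrindene with a C3=C5 double bond.
- **Enabling feature.** In ring A (C1, C2, C3, C4, C5, C10) the sp2 carbon C4 lies between the two oxygen-bearing carbons C3 and C5. This C3–C4–C5 allyl triad is exactly what results from opening a cyclopropane C3–C4–C5 fused to a five-membered ring C10–C1–C2–C3–C5.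
- **Forward order.** Ring B comes from (+)-dihydrocarvone. C10 is quaternised with methyl acrylate (C1–C3), and McMurry coupling closes the five-membered ring. The isopropenyl group is oxidised to the acrylate, and CBr2 brings C4. Silver angelate expands the ring to ring A and installs the ester, Me2Zn brings C15, and singlet oxygen finishes.
- **Stereochemistry.** C7 comes from the chiral pool and C10 from the (R)-1-phenylethylamine auxiliary. C3 is set by pseudo-axial α capture of the allyl cation, and C5 by α-face attack of singlet oxygen anti to C14. The Z olefin comes from angelic acid, which is used only as a nucleophile.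

Key step: step 10

Convention: the eudesmane numbering of the target is kept for every intermediate. Ring A is C1–C5 and C10, ring B is C5–C10, C14 sits on C10, C15 on C4, and the side chain C11–C13 on C7. α is the face opposite to C14.

Assumption: commercial (+)-dihydrocarvone is the 5R compound sold as a mixture of C2 epimers. C2 becomes planar in step 1, so the mixture is used as such.

**Step 1**
Reactants: 1 (+)-dihydrocarvone; 2 (R)-(+)-1-phenylethylamine; 3 methyl acrylate
Product: 6 keto ester methyl 3-[(1S,4R)-1-methyl-2-oxo-4-(prop-1-en-2-yl)cyclohexyl]propanoate, via ketimine 4 (not isolated), via Michael adduct imine 5 (not isolated)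
Conditions: (a) 2, toluene, Dean–Stark, reflux; (b) 3, THF, 40 °C; (c) 10% aq AcOH, THF, rt
Reagents that add atoms: methyl acrylate 3, C=CC(=O)OC; water, O
Why: Asymmetric Michael addition of a chiral imine through its more substituted secondary enamine tautomer (aza-ene-like, with internal N–H transfer), in which the (R)-1-phenylethyl group shields one enamine face so that the acrylate chain enters at C10 trans to the C7 isopropenyl group and C14 ends β, after which hydrolysis frees the ketone and the auxiliary.

**Step 2**
Reactants: 6 keto ester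
Product: 7 diol 3-[(1S,4R)-2-hydroxy-1-methyl-4-(prop-1-en-2-yl)cyclohexyl]propan-1-ol (C5 carbinol epimers)
Conditions: LiAlH4, THF, 0 °C
Reagents that add atoms: none
Why: Exhaustive hydride reduction of ketone and ester, the new C5 carbinol centre being of no consequence because it is oxidised again in step 3.

**Step 3**
Reactants: 7 diol
Product: 8 keto aldehyde 3-[(1S,4R)-1-methyl-2-oxo-4-(prop-1-en-2-yl)cyclohexyl]propanal
Conditions: Dess–Martin periodinane, CH2Cl2, 0 °C to rt
Reagents that add atoms: none
Why: Dess–Martin oxidation of both alcohols under neutral conditions, which avoids aldol closure of the 1,5-keto aldehyde and cannot touch the quaternary C10 or the remote C7.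

**Step 4**
Reactants: 8 keto aldehyde
Product: 9 A-nor diene (3aR,6R)-3a-methyl-6-(prop-1-en-2-yl)-3,3a,4,5,6,7-hexahydro-2H-indene (five-membered ring C10–C1–C2–C3–C5 with C3=C5; 10β-methyl; 7β-isopropenyl)
Conditions: TiCl3(DME)1.5, Zn–Cu, DME, reflux, slow addition of 8
Reagents that add atoms: none
Why: Intramolecular McMurry coupling of a 1,5-keto aldehyde, a standard entry to cyclopentenes, closes the five-membered ring as the C3=C5 olefin and leaves the isolated isopropenyl group alone.

**Step 5**
Reactants: 9 A-nor diene
Product: 12 allylic alcohol 2-[(3aR,6R)-3a-methyl-3,3a,4,5,6,7-hexahydro-2H-inden-6-yl]prop-2-en-1-ol, via allyllithium 10 (not isolated), via allylboronate 11 (not isolated)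
Conditions: n-BuLi, TMEDA, hexane, rt; B(OMe)3, THF, −78 °C; H2O2, aq NaOH, 0 °C
Reagents that add atoms: hydrogen peroxide, OO
Why: Allylic lithiation takes the methyl group of the 1,1-disubstituted olefin (as it does with limonene), and borate trapping followed by oxidation gives the primary allylic alcohol, allylic transposition being degenerate and no stereocentre being touched.

**Step 6**
Reactants: 12 allylic alcohol
Product: 13 enal 2-[(3aR,6R)-3a-methyl-3,3a,4,5,6,7-hexahydro-2H-inden-6-yl]prop-2-enal
Conditions: MnO2, CH2Cl2, rt
Reagents that add atoms: none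
Why: Chemoselective MnO2 oxidation of an allylic alcohol to the 2-substituted acrolein without action on the olefins.

**Step 7**
Reactants: 13 enal
Product: 14 acrylic acid 2-[(3aR,6R)-3a-methyl-3,3a,4,5,6,7-hexahydro-2H-inden-6-yl]prop-2-enoic acid
Conditions: NaClO2, NaH2PO4, 2-methyl-2-butene, t-BuOH/H2O, 0 °C to rt
Reagents that add atoms: sodium chlorite, [Na+].[O-]Cl=O
Why: Pinnick oxidation, the usual way from 2-substituted acroleins to acrylic acids, with 2-methyl-2-butene in excess to take up HOCl before it reaches the C3=C5 olefin.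

**Step 8**
Reactants: 14 acrylic acid
Product: 15 A-nor acrylate methyl 2-[(3aR,6R)-3a-methyl-3,3a,4,5,6,7-hexahydro-2H-inden-6-yl]prop-2-enoate
Conditions: MeI, K2CO3, DMF, rt
Reagents that add atoms: iodomethane, CI
Why: Carboxylate O-alkylation (SN2 on MeI) under conditions too mild to move the acrylate double bond or to epimerise C7.

**Step 9**
Reactants: 15 A-nor acrylate
Product: 16 gem-dibromocyclopropane (3α,5α-dibromomethano adduct of 15; cyclopropane C3–C4–C5 on the α face; C4 = CBr2)
Conditions: CHBr3, KOt-Bu, pentane, −20 to 0 °C; cold filtration, used at once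
Reagents that add atoms: bromoform, BrC(Br)Br
Why: Dibromocarbene [2+1] cycloaddition, in which the electrophilic carbene picks the electron-rich trisubstituted C3=C5 olefin over the electron-poor acrylate and adds anti to C14, the two new centres C3 and C5 being erased in step 10.

**Step 10**
Reactants: 16 gem-dibromocyclopropane; 17 angelic acid
Product: 19 methyl 3α-angeloyloxy-4-bromo-15-noreudesma-4,11(13)-dien-12-oate, via bromoallyl cation 18 (not isolated)
Conditions: 17, Ag2O, 4 Å MS, CH2Cl2, dark, rt; then 16, 0 °C to rt
Reagents that add atoms: angelic acid 17, C/C=C(/C)C(=O)O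
Why: Silver ion pulls off the endo bromide of 16 while the shared C3–C5 bond opens in a disrotatory two-electron electrocyclic process, so that the five-membered ring C10–C1–C2–C3–C5 and the cyclopropane merge into six-membered ring A as the 4-bromoallyl cation 18 (C3–C4–C5), which angelate captures at C3. The closest known reaction type is the silver-salt-promoted ring expansion of 6,6-dibromobicyclo[3.1.0]hexanes to 2-bromocyclohex-2-enyl carboxylates, ethers and amines. No ring is closed by bond formation: ring A arises by cleavage of the zero-atom bridge of the bicyclo[3.1.0]hexane, and the only new bond is the intermolecular C3–O bond. The new stereocentre C3 is controlled by the ring A half-chair that the quaternary C10 and the equatorial C7 side chain fix, since the pseudo-axial line of attack at C3 lies on the α face, which is also the face from which the silver-bound bromide leaves and on which the carboxylate of the ion pair sits, and this line avoids A1,2 strain with the C4 bromine. The step needs regioselectivity for C3 over C5, which is secured by the fully substituted, neopentyl-type C5 and by the gain of the tetrasubstituted C4=C5 bond, as in silver-assisted solvolyses of 2,2-dialkyl gem-dibromocyclopropanes that end at the less substituted terminus, while proton loss is held back by a high carboxylate concentration in a non-basic medium. Because angelate enters as a nucleophile and is never activated at its acyl carbon, the Z geometry is kept.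

**Step 11**
Reactants: 19 bromide
Product: 20 methyl 3α-angeloyloxyeudesma-4,11(13)-dien-12-oate
Conditions: Me2Zn, Pd(P(t-Bu)3)2 (cat.), THF, rt to 45 °C
Reagents that add atoms: dimethylzinc, C[Zn]C
Why: Negishi coupling of a hindered alkenyl bromide, in which oxidative addition of zerovalent palladium into C4–Br outruns ionisation of the allylic ester because the olefin is tetrasubstituted, so that C15 is attached and C3 stays untouched.

**Step 12**
Reactants: 20 methyl 3α-angeloyloxyeudesma-4,11(13)-dien-12-oate
Product: 21 methyl 3α-angeloyloxy-5α-hydroperoxyeudesma-4(15),11(13)-dien-12-oate (target)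
Conditions: O2, 5,10,15,20-tetraphenylporphyrin (cat.), CH2Cl2, visible light, −20 °C; no reductive work-up
Reagents that add atoms: dioxygen, O=O
Why: Schenck ene reaction, in which singlet oxygen reacts only with the electron-rich tetrasubstituted C4=C5 olefin, attacks the α face anti to the axial C14 methyl group and, since on that face only the C15 hydrogens are aligned (H-3 is β and H-6α is equatorial), places OOH on C5α and moves the double bond to C4=C15.

**Compound list**

1 | (+)-dihydrocarvone, (5R)-2-methyl-5-(prop-1-en-2-yl)cyclohexan-1-one, C2 epimers | CC1CC[C@@H](C(C)=C)CC1=O | starting material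
2 | (R)-(+)-1-phenylethylamine | C[C@@H](N)c1ccccc1 | starting material
3 | methyl acrylate | C=CC(=O)OC | starting material
4 | ketimine of 1 and 2 | CC1CC[C@@H](C(C)=C)CC1=N[C@H](C)c1ccccc1 | intermediate
5 | Michael adduct imine | C=C(C)[C@@H]1CC[C@@](C)(CCC(=O)OC)C(=N[C@H](C)c2ccccc2)C1 | intermediate
6 | methyl 3-[(1S,4R)-1-methyl-2-oxo-4-(prop-1-en-2-yl)cyclohexyl]propanoate | C=C(C)[C@@H]1CC[C@@](C)(CCC(=O)OC)C(=O)C1 | intermediate
7 | 3-[(1S,4R)-2-hydroxy-1-methyl-4-(prop-1-en-2-yl)cyclohexyl]propan-1-ol, carbinol epimers | C=C(C)[C@@H]1CC[C@@](C)(CCCO)C(O)C1 | intermediate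
8 | 3-[(1S,4R)-1-methyl-2-oxo-4-(prop-1-en-2-yl)cyclohexyl]propanal | C=C(C)[C@@H]1CC[C@@](C)(CCC=O)C(=O)C1 | intermediate
9 | A-nor diene, (3aR,6R)-3a-methyl-6-(prop-1-en-2-yl)-3,3a,4,5,6,7-hexahydro-2H-indene | C=C(C)[C@@H]1CC[C@@]2(C)CCC=C2C1 | intermediate
10 | allyllithium of 9 | [Li]CC(=C)[C@@H]1CC[C@@]2(C)CCC=C2C1 | intermediate
11 | dimethyl allylboronate of 9 | COB(OC)CC(=C)[C@@H]1CC[C@@]2(C)CCC=C2C1 | intermediate
12 | A-nor allylic alcohol | C=C(CO)[C@@H]1CC[C@@]2(C)CCC=C2C1 | intermediate
13 | A-nor enal | C=C(C=O)[C@@H]1CC[C@@]2(C)CCC=C2C1 | intermediate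
14 | A-nor acrylic acid | C=C(C(=O)O)[C@@H]1CC[C@@]2(C)CCC=C2C1 | intermediate
15 | A-nor acrylate, methyl 2-[(3aR,6R)-3a-methyl-3,3a,4,5,6,7-hexahydro-2H-inden-6-yl]prop-2-enoate | C=C(C(=O)OC)[C@@H]1CC[C@@]2(C)CCC=C2C1 | intermediate
16 | 3α,5α-dibromomethano adduct of 15 | C=C(C(=O)OC)[C@@H]1CC[C@@]2(C)CC[C@H]3C(Br)(Br)[C@@]23C1 | intermediate
17 | angelic acid, (Z)-2-methylbut-2-enoic acid | C/C=C(/C)C(=O)O | starting material
18 | 4-bromoallyl cation (C3–C4–C5) | C=C(C(=O)OC)[C@@H]1CC[C@@]2(C)CC[CH+]C(Br)=C2C1 | intermediate
19 | methyl 3α-angeloyloxy-4-bromo-15-noreudesma-4,11(13)-dien-12-oate | C=C(C(=O)OC)[C@@H]1CC[C@@]2(C)CC[C@@H](OC(=O)/C(C)=C\C)C(Br)=C2C1 | intermediate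
20 | methyl 3α-angeloyloxyeudesma-4,11(13)-dien-12-oate | C=C(C(=O)OC)[C@@H]1CC[C@@]2(C)CC[C@@H](OC(=O)/C(C)=C\C)C(C)=C2C1 | intermediate
21 | methyl 3α-angeloyloxy-5α-hydroperoxyeudesma-4(15),11(13)-dien-12-oate (CNP0137897.2) | C=C(C(=O)OC)[C@@H]1CC[C@@]2(C)CC[C@@H](OC(=O)/C(C)=C\C)C(=C)[C@]2(OO)C1 | target

Total step count: 12. Longest linear sequence: 12 steps (from 1).

**Steps most likely to fail**

**Step 10.** The allyl cation may lose a proton, or it may be captured with poor regio- or facial selectivity.
- The fallback separates ring expansion from ester introduction. It sets out from 16 and comes back at 19.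
- Opening of 16 with AgNO3 in aqueous acetone should give the epimeric 3-hydroxy bromides F1.
- Dess–Martin oxidation funnels both epimers into the bromo enone F2.
- Luche reduction (NaBH4, CeCl3·7H2O, MeOH), with hydride entering axially from the α face, should give the 3β-alcohol F3.
- Mitsunobu esterification with 17 (PPh3, DIAD, toluene) inverts C3 and again uses angelate only as a nucleophile, which leads to 19.

**Step 12.** Singlet oxygen may attack the β face, or react slowly, because the pseudo-axial 3α-ester screens the α face. Hydrogen abstraction from C6 may then compete.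
- The fallback uses a hydroxy-directed photooxygenation. It sets out from 16 and comes back at 21.
- Opening of 16 with AgNO3 in aqueous acetone, under the same stereocontrol as in step 10, should give the 3α-hydroxy bromide F4.
- Negishi methylation with excess Me2Zn gives the 3α-allylic alcohol F5.
- Photooxygenation in a non-polar solvent should give the hydroxy hydroperoxide F6, because the pseudo-axial hydroxyl group hydrogen-bonds to the incoming oxygen and steers it to the α face.
- Silylation of the more acidic and more exposed OOH terminus (Et3SiCl, Et3N, low temperature) gives the silyl peroxide F7.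
- Esterification of the 3α-hydroxyl group with the mixed anhydride of 17 and 2,4,6-trichlorobenzoic acid (Yamaguchi-type, no nucleophilic catalyst) gives the protected ester F8.
- HF·pyridine frees 21.

**Step 9.** Carbene transfer to the olefin next to the quaternary C10 may be slow. Bromoform-derived species may attack the acrylate, and the adduct may ionise during isolation.
- The fallback raises the nucleophilicity of the C3=C5 bond. It sets out from 15 and comes back at 19.
- mCPBA epoxidation of the trisubstituted olefin gives the α-epoxide F9.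
- Meinwald rearrangement (BF3·OEt2, hydride shift from C3 to C5) gives the A-nor 3-ketone F10.
- TMSCl, NaI and Et3N in MeCN give the thermodynamic silyl enol ether F11.
- Dibromocarbene adds to this far more electron-rich olefin to give the siloxy dibromocyclopropane F12.
- On warming, F12 expands with loss of the silyl group to the bromo enone F2.
- Luche reduction to the 3β-alcohol F3 and Mitsunobu inversion with 17 then lead to 19.

**Further compounds**

F1 | step 10 | methyl 4-bromo-3-hydroxy-15-noreudesma-4,11(13)-dien-12-oate, C3 epimers | C=C(C(=O)OC)[C@@H]1CC[C@@]2(C)CCC(O)C(Br)=C2C1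
F2 | step 10 | methyl 4-bromo-3-oxo-15-noreudesma-4,11(13)-dien-12-oate | C=C(C(=O)OC)[C@@H]1CC[C@@]2(C)CCC(=O)C(Br)=C2C1
F3 | step 10 | methyl 4-bromo-3β-hydroxy-15-noreudesma-4,11(13)-dien-12-oate | C=C(C(=O)OC)[C@@H]1CC[C@@]2(C)CC[C@H](O)C(Br)=C2C1
F4 | step 12 | methyl 4-bromo-3α-hydroxy-15-noreudesma-4,11(13)-dien-12-oate | C=C(C(=O)OC)[C@@H]1CC[C@@]2(C)CC[C@@H](O)C(Br)=C2C1
F5 | step 12 | methyl 3α-hydroxyeudesma-4,11(13)-dien-12-oate | C=C(C(=O)OC)[C@@H]1CC[C@@]2(C)CC[C@@H](O)C(C)=C2C1
F6 | step 12 | methyl 5α-hydroperoxy-3α-hydroxyeudesma-4(15),11(13)-dien-12-oate | C=C(C(=O)OC)[C@@H]1CC[C@@]2(C)CC[C@@H](O)C(=C)[C@]2(OO)C1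
F7 | step 12 | methyl 3α-hydroxy-5α-(triethylsilylperoxy)eudesma-4(15),11(13)-dien-12-oate | C=C(C(=O)OC)[C@@H]1CC[C@@]2(C)CC[C@@H](O)C(=C)[C@]2(OO[Si](CC)(CC)CC)C1
F8 | step 12 | methyl 3α-angeloyloxy-5α-(triethylsilylperoxy)eudesma-4(15),11(13)-dien-12-oate | C=C(C(=O)OC)[C@@H]1CC[C@@]2(C)CC[C@@H](OC(=O)/C(C)=C\C)C(=C)[C@]2(OO[Si](CC)(CC)CC)C1
F9 | step 9 | 3α,5α-epoxide of 15 | C=C(C(=O)OC)[C@@H]1CC[C@@]2(C)CC[C@H]3O[C@@]23C1
F10 | step 9 | A-nor 3-ketone (C5 epimers) | C=C(C(=O)OC)[C@@H]1CC[C@@]2(C)CCC(=O)C2C1
F11 | step 9 | A-nor 3-(trimethylsilyloxy)-3(5)-ene | C=C(C(=O)OC)[C@@H]1CC[C@@]2(C)CCC(O[Si](C)(C)C)=C2C1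
F12 | step 9 | 3α,5α-dibromomethano adduct of F11 | C=C(C(=O)OC)[C@@H]1CC[C@@]2(C)CC[C@@]3(O[Si](C)(C)C)C(Br)(Br)[C@@]23C1
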